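**Plan**

Numbering is prostanoid: C1 = ester carbon, ring = C8–C12, C20 = chain methyl. The hardest feature is the C8–C12 bond. It joins an epimerisable C8–H centre to a tertiary allylic acetate with the two chains cis, inside a base-intolerant enone oxygenated 1,4 at C9 and C12.
Cuts: C8–C12 first (retro-4π, cyclopentenone back to a furyl carbinol), then C4–C5 (alkenylzinc + aldehyde), C7–C8 (propargylation) and C12–C13 (furan alkylation).
Forward: C12–C13, C7–C8 and C4–C5 are joined in that order on a flat, base-tolerant 2,5-disubstituted furan. The only ring arises last from the complete C1–C20 chain, and only one acetylation follows it.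
Enabling feature: C9(=O)–C10=C11–C12(O) is the carbon/oxygen pattern of an opened furan. The oxygen on C12 stands trans to C7 on C8, which is the outcome of a conrotatory closure of the C8–C12 pentadienyl cation (oxa-Piancatelli). Adding a C13 nucleophile to a C12 ketone anti to C7 would give the opposite relation.
Stereochemistry: C4 comes from a ligand-controlled alkenylzinc addition. C8 and C12 are set together in the key step, relative by conrotation and absolute by a chiral Brønsted acid. 14Z comes from Lindlar reduction and 5E from syn hydroboration.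

Key step: step 8

Assumption: the sense of induction of the chiral acid in step 8 cannot be derived from a reliable model. The (R)-acid is written, and its available antipode replaces it if a test run on 17 shows the opposite sense.

**Step 1**
Reactants: 1 oct-2-yn-1-ol
Product: 2 (Z)-oct-2-en-1-ol
Conditions: H2 (1 atm), Lindlar catalyst, quinoline, MeOH, rt
Reagents that add atoms: none
Why: Lindlar semihydrogenation adds H2 syn on poisoned Pd and stops at the alkene, which fixes the 14Z geometry.

**Step 2**
Reactants: 2 (Z)-oct-2-en-1-ol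
Product: 3 (Z)-1-bromooct-2-ene
Conditions: CBr4, PPh3, CH2Cl2, 0 °C
Reagents that add atoms: carbon tetrabromide, BrC(Br)(Br)Br
Why: The Appel reaction replaces the primary allylic OH by SN2 at low temperature and should cause neither allylic shift nor Z/E isomerisation.

**Step 3**
Reactants: 4 2-(diethoxymethyl)furan (furfural diethyl acetal); 3 (Z)-1-bromooct-2-ene
Product: 7 5-[(Z)-oct-2-en-1-yl]furan-2-carbaldehyde, via 5-lithiofuran acetal 5 (not isolated), via alkylated acetal 6 (not isolated)
Conditions: n-BuLi, THF, −78 to 0 °C; 3, −78 °C to rt; then 1 M HCl, THF, rt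
Reagents that add atoms: water, O
Why: α-Lithiation of the furan at C5 and SN2 alkylation with the primary allylic bromide form C12–C13, with the formyl carbon in place as its acetal before the acidic furfurylic/allylic C13 methylene exists, and the acetal is hydrolysed in the work-up (heteroaryl lithiation/alkylation, acetal hydrolysis).

**Step 4**
Reactants: 7 5-[(Z)-oct-2-en-1-yl]furan-2-carbaldehyde; 8 3-bromoprop-1-yne (propargyl bromide)
Product: 10 1-{5-[(Z)-oct-2-en-1-yl]furan-2-yl}but-3-yn-1-ol (racemic at C8), via allenylzinc bromide 9 (not isolated)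
Conditions: Zn dust, THF, 0 °C to rt; aqueous work-up
Reagents that add atoms: none
Why: In the Barbier propargylation the allenylzinc adds through its γ-carbon (SE2′) to give the homopropargylic alcohol and the C7–C8 bond, and the carbinol centre is left racemic because step 8 erases it.

**Step 5**
Reactants: 10 1-{5-[(Z)-oct-2-en-1-yl]furan-2-yl}but-3-yn-1-ol
Product: 11 tert-butyldimethylsilyl ether of 10 (racemic)
Conditions: TBSCl, imidazole, DMF, rt
Reagents that add atoms: tert-butyldimethylsilyl chloride, CC(C)(C)[Si](C)(C)Cl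
Why: Standard silylation masks the OH, which would otherwise consume the borane and the zinc reagent of step 6 and act as an achiral ligand on zinc.

**Step 6**
Reactants: 11 TBS ether of 10; 12 methyl 4-oxobutanoate
Product: 16 methyl (4S,5E)-4-acetoxy-8-[(tert-butyldimethylsilyl)oxy]-8-{5-[(Z)-oct-2-en-1-yl]furan-2-yl}oct-5-enoate (both C8 epimers), via alkenylborane 13 (not isolated), via alkenylzinc 14 (not isolated), via zinc alkoxide 15 (not isolated)
Conditions: Cy2BH (1.0 equiv), PhMe, 0 °C to rt; Me2Zn, −78 °C; (+)-MIB (5 mol %), 12, −10 °C; then Ac2O, −10 °C to rt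
Reagents that add atoms: acetic anhydride, CC(=O)OC(C)=O
Why: Syn hydroboration of the terminal alkyne (faster than that of the internal Z-alkene) gives the (E)-alkenylborane, B-to-Zn exchange and amino-alcohol-catalysed asymmetric alkenylzinc addition form C4–C5 by ligand-directed attack on the Re face of 12 (4S), and Ac2O traps the zinc alkoxide before it can lactonise onto C1.

**Step 7**
Reactants: 16 silyl ether
Product: 17 methyl (4S,5E)-4-acetoxy-8-hydroxy-8-{5-[(Z)-oct-2-en-1-yl]furan-2-yl}oct-5-enoate (both C8 epimers)
Conditions: TBAF, AcOH (1:1), THF, rt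
Reagents that add atoms: none
Why: Fluoride-induced desilylation in a buffered medium should spare the acetate, the methyl ester and the acid-labile furyl carbinol.

**Step 8**
Reactants: 17 furyl carbinol
Product: 20 methyl (4S,5E)-4-acetoxy-7-{(1S,5R)-5-hydroxy-5-[(Z)-oct-2-en-1-yl]-2-oxocyclopent-3-en-1-yl}hept-5-enoate, via hemiketal 18 (not isolated), via pentadienyl cation 19 (not isolated)
Conditions: (R)-3,3′-bis(2,4,6-triisopropylphenyl)-BINOL N-triflylphosphoramide (10 mol %), H2O (5 equiv), PhMe, 25 °C
Reagents that add atoms: water, O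
Why: Proposed new method: the acid ionises either C8 epimer of 17 to the same 5-alkylfurfuryl cation, water adds at the furan carbon that bears the octenyl chain (C12) to give hemiketal 18, and ring opening gives the 1,4-dihydroxypentadienyl cation 19, which forms the C8–C12 bond and the five-membered carbocycle by a conrotatory 4π electrocyclisation (Nazarov mode of closure). The closest known reaction types are the racemic oxa-Piancatelli rearrangement of 5-alkyl-2-furyl homoallyl carbinols in buffered water or with Dy(OTf)3 (same substrate class) and the chiral-Brønsted-acid-catalysed aza-Piancatelli and Nazarov reactions, so that only water as nucleophile under a chiral acid is new. The relative configuration follows from orbital symmetry: C7 on C8 and OH on C12 take the outside positions of the U-shaped cation, so conrotation places them trans and the two chains cis, under kinetic control and independent of which C8 epimer is the more stable. The absolute configuration (8S,12R) must come from the chiral anion, which is expected to stay hydrogen-bonded to the C9–OH and C12–OH groups of 19 and thus to favour one of the two conrotatory senses; C4 is too remote to interfere, but it turns any leakage into a diastereomer that can be removed. The choice of C8 rather than the more acidic C13 as the bond-forming terminus is fixed by the position of the carbinol. The 5-alkyl group should make ionisation easy enough at 25 °C to spare both esters, the allylic acetate, both alkenes and the C8–H of the product.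

**Step 9**
Reactants: 20 hydroxy enone
Product: 21 methyl (4S,5E)-4-acetoxy-7-{(1S,5R)-5-acetoxy-5-[(Z)-oct-2-en-1-yl]-2-oxocyclopent-3-en-1-yl}hept-5-enoate (target)
Conditions: Ac2O, Sc(OTf)3 (3 mol %), MeCN, −20 °C
Reagents that add atoms: acetic anhydride, CC(=O)OC(C)=O
Why: Lewis-acid-catalysed acylation esterifies hindered tertiary alcohols at low temperature without base, so that enolisation at C8, retro-aldol cleavage and E1cB loss of acetate should be avoided, while the electron-poor enone disfavours ionisation at C12.

**Compound list**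

1 | oct-2-yn-1-ol | CCCCCC#CCO | starting material
2 | (Z)-oct-2-en-1-ol | CCCCC/C=C\CO | intermediate
3 | (Z)-1-bromooct-2-ene | CCCCC/C=C\CBr | intermediate
4 | 2-(diethoxymethyl)furan | CCOC(OCC)c1ccco1 | starting material
5 | [5-(diethoxymethyl)furan-2-yl]lithium | CCOC(OCC)c1ccc([Li])o1 | intermediate
6 | 2-(diethoxymethyl)-5-[(Z)-oct-2-en-1-yl]furan | CCCCC/C=C\Cc1ccc(C(OCC)OCC)o1 | intermediate
7 | 5-[(Z)-oct-2-en-1-yl]furan-2-carbaldehyde | CCCCC/C=C\Cc1ccc(C=O)o1 | intermediate
8 | 3-bromoprop-1-yne | C#CCBr | starting material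
9 | allenylzinc bromide | C=C=C[Zn]Br | intermediate
10 | 1-{5-[(Z)-oct-2-en-1-yl]furan-2-yl}but-3-yn-1-ol (racemic) | CCCCC/C=C\Cc1ccc(C(O)CC#C)o1 | intermediate
11 | TBS ether of 10 (racemic) | CCCCC/C=C\Cc1ccc(C(CC#C)O[Si](C)(C)C(C)(C)C)o1 | intermediate
12 | methyl 4-oxobutanoate | COC(=O)CCC=O | starting material
13 | (E)-alkenyl(dicyclohexyl)borane from 11 | CCCCC/C=C\Cc1ccc(C(C/C=C/B(C2CCCCC2)C2CCCCC2)O[Si](C)(C)C(C)(C)C)o1 | intermediate
14 | (E)-alkenyl(methyl)zinc from 13 | CCCCC/C=C\Cc1ccc(C(C/C=C/[Zn]C)O[Si](C)(C)C(C)(C)C)o1 | intermediate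
15 | methylzinc (4S)-alkoxide | CCCCC/C=C\Cc1ccc(C(C/C=C/[C@H](CCC(=O)OC)O[Zn]C)O[Si](C)(C)C(C)(C)C)o1 | intermediate
16 | methyl (4S,5E)-4-acetoxy-8-(TBSO)-8-{5-[(Z)-oct-2-en-1-yl]furan-2-yl}oct-5-enoate (C8 epimers) | CCCCC/C=C\Cc1ccc(C(C/C=C/[C@H](CCC(=O)OC)OC(C)=O)O[Si](C)(C)C(C)(C)C)o1 | intermediate
17 | methyl (4S,5E)-4-acetoxy-8-hydroxy-8-{5-[(Z)-oct-2-en-1-yl]furan-2-yl}oct-5-enoate (C8 epimers) | CCCCC/C=C\Cc1ccc(C(O)C/C=C/[C@H](CCC(=O)OC)OC(C)=O)o1 | intermediate
18 | 5-hydroxy-5-octenyl-2-alkylidene-2,5-dihydrofuran (hemiketal, C7 cis to ring O) | CCCCC/C=C\CC1(O)C=C/C(=C/C/C=C/[C@H](CCC(=O)OC)OC(C)=O)O1 | intermediate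
19 | 1,4-dihydroxypentadienyl cation C8–C12 (drawn as O-protonated C12 ketone of the Z-enedione C8 enol) | CCCCC/C=C\CC(=[OH+])/C=C\C(O)=C\C/C=C/[C@H](CCC(=O)OC)OC(C)=O | intermediate
20 | methyl (4S,5E)-4-acetoxy-7-{(1S,5R)-5-hydroxy-5-[(Z)-oct-2-en-1-yl]-2-oxocyclopent-3-en-1-yl}hept-5-enoate | CCCCC/C=C\C[C@@]1(O)C=CC(=O)[C@H]1C/C=C/[C@H](CCC(=O)OC)OC(C)=O | intermediate
21 | methyl (4S,5E)-4-acetoxy-7-{(1S,5R)-5-acetoxy-5-[(Z)-oct-2-en-1-yl]-2-oxocyclopent-3-en-1-yl}hept-5-enoate | CCCCC/C=C\C[C@@]1(OC(C)=O)C=CC(=O)[C@H]1C/C=C/[C@H](CCC(=O)OC)OC(C)=O | target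

**Totals**

Total step count: 9. Longest linear sequence: 9 steps (1 to 21). Compounds 4, 8 and 12 are bought.

**Steps most likely to fail**

1. Step 8. The anion may discriminate poorly between the two conrotatory senses. The furfuryl cation may also lose a proton from C7 or C13 faster than water captures it at C12. The fallback sets out from 17 and returns at 20. Carbinol 17 is rearranged under the known achiral conditions for 5-alkylfuryl homoallyl carbinols (Dy(OTf)3 cat., t-BuOH/H2O, 80 °C, or phosphate buffer pH 5, reflux). This should give the trans-O/C7 relation in both ring senses, that is 20 together with the (4S,8R,12S) ring diastereomer F1. Because C4 is already fixed, the two are diastereomers and are separated by preparative HPLC. Compound 20 then enters step 9.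

2. Step 9. The hindered tertiary alcohol may acylate more slowly than the β-hydroxy ketone undergoes retro-aldol opening or C8 epimerises through the enol. The fallback sets out from 20 and returns at 21, and it removes the ketone for the duration of the acylation.
   - Luche reduction (NaBH4, CeCl3, MeOH, −78 °C) should give the C9,C12-diol F2.
   - TESCl/imidazole should silylate only the secondary C9 hydroxyl to give the mono-TES ether F3.
   - Ac2O, DMAP, Et3N can then be used without risk to C8 and should give the tertiary acetate F4.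
   - HF·pyridine frees the C9 allylic alcohol F5.
   - Dess–Martin oxidation restores the enone of 21.

3. Step 6. Facial selectivity may be low with the unbranched, ester-bearing aldehyde, and the zinc alkoxide may lactonise before it is trapped. The fallback sets out from 11 and returns at 16, and it sets C4 by reduction instead of addition.
   - Hydrozirconation of 11 with the Schwartz reagent should give the (E)-alkenylzirconocene chloride F6.
   - Cu(I)-catalysed acylation with methyl 4-chloro-4-oxobutanoate should give the (E)-enone F7.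
   - CBS reduction with (R)-Me-CBS and catecholborane at −78 °C should give the (4S)-allylic alcohol F8.
   - F8 is acetylated at once (Ac2O, pyridine) to give 16.

**Further compounds**

F1 | step 8 | methyl (4S,5E)-4-acetoxy-7-{(1R,5S)-5-hydroxy-5-[(Z)-oct-2-en-1-yl]-2-oxocyclopent-3-en-1-yl}hept-5-enoate | CCCCC/C=C\C[C@]1(O)C=CC(=O)[C@@H]1C/C=C/[C@H](CCC(=O)OC)OC(C)=O
F2 | step 9 | C9,C12-diol from Luche reduction of 20 (C9 configuration open) | CCCCC/C=C\C[C@@]1(O)C=CC(O)[C@H]1C/C=C/[C@H](CCC(=O)OC)OC(C)=O
F3 | step 9 | C9 triethylsilyl ether of F2 | CCCCC/C=C\C[C@@]1(O)C=CC(O[Si](CC)(CC)CC)[C@H]1C/C=C/[C@H](CCC(=O)OC)OC(C)=O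
F4 | step 9 | C12 acetate of F3 | CCCCC/C=C\C[C@@]1(OC(C)=O)C=CC(O[Si](CC)(CC)CC)[C@H]1C/C=C/[C@H](CCC(=O)OC)OC(C)=O
F5 | step 9 | C9 alcohol, C4,C12-diacetate | CCCCC/C=C\C[C@@]1(OC(C)=O)C=CC(O)[C@H]1C/C=C/[C@H](CCC(=O)OC)OC(C)=O
F6 | step 6 | (E)-alkenylzirconocene chloride from 11 | CCCCC/C=C\Cc1ccc(C(C/C=C/[Zr](Cl)(C2C=CC=C2)C2C=CC=C2)O[Si](C)(C)C(C)(C)C)o1
F7 | step 6 | methyl (5E)-8-(TBSO)-8-{5-[(Z)-oct-2-en-1-yl]furan-2-yl}-4-oxooct-5-enoate | CCCCC/C=C\Cc1ccc(C(C/C=C/C(=O)CCC(=O)OC)O[Si](C)(C)C(C)(C)C)o1
F8 | step 6 | methyl (4S,5E)-4-hydroxy-8-(TBSO)-8-{5-[(Z)-oct-2-en-1-yl]furan-2-yl}oct-5-enoate | CCCCC/C=C\Cc1ccc(C(C/C=C/[C@H](CCC(=O)OC)O)O[Si](C)(C)C(C)(C)C)o1
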